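The γ-lactone is built last, on the finished ten-membered ring. The future exocyclic methylene carbon (C13) is first attached as an O–CH2 tether to the oxygen on C4, as a 2-(alkoxymethyl)malonic acid. One oxidation with Mn(OAc)3 then generates the malonyl radical at C3, joins C3 to C3a by 5-exo attack on the C3a=C11a ring alkene and lactonises the new C11a radical through a carboxyl group (O1–C11a). The step exploits the C4 oxygen that flanks the C3a–C11a edge of the carbocycle. Decarboxylation and β-elimination of O4 from C13 then unveil the α-methylene lactone, and a Mitsunobu esterification inverts C4.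

Key step: step 14

Remarks on the chemistry:
- Ring compounds are discussed with the cyclodeca[b]furan locants of the target (O1, C2, C3, C3a, C4 … C11, C11a); C13 is the exocyclic methylene carbon and C14 the hydroxymethyl carbon on C10.
- The ring alkene formed in step 10 is drawn and named as 2Z; any 2E isomer is carried along, because step 14 is expected to be convergent.
- The sense of induction in step 7 is assumed to follow that of dialkylzinc additions with the same ligand; the other ligand enantiomer is used if the assignment proves reversed.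

Step 1
Reactants: 1 (R)-(−)-linalool
Product: 2 triethyl{[(3R)-3,7-dimethylocta-1,6-dien-3-yl]oxy}silane
Conditions: Et3SiOTf, 2,6-lutidine, CH2Cl2, 0 °C
Reagents that add atoms: triethylsilyl trifluoromethanesulfonate, CC[Si](CC)(CC)OS(=O)(=O)C(F)(F)F
Why: Silyl ether formation with the triflate and 2,6-lutidine protects the hindered tertiary alcohol of the chiral-pool terpene, whose stereocentre becomes C6 (6R) and is not touched again.

Step 2
Reactants: 2
Product: 4 (3R)-3,7-dimethyl-3-[(triethylsilyl)oxy]oct-6-en-1-ol, via B-alkyl-9-BBN adduct 3 (not isolated)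
Conditions: 9-BBN-H, THF, 0 to 50 °C; then NaOH (aq), H2O2, 0 °C
Reagents that add atoms: hydrogen peroxide, OO
Why: Brown hydroboration–oxidation: 9-BBN-H adds anti-Markovnikov to the monosubstituted vinyl group only, leaving the trisubstituted alkene, and alkaline H2O2 replaces boron by OH without change at the quaternary centre.

Step 3
Reactants: 4
Product: 6 (4R)-6-hydroxy-4-methyl-4-[(triethylsilyl)oxy]hexanal, via ozonide 5 (not isolated)
Conditions: O3, CH2Cl2, −78 °C; then PPh3, −78 °C to rt
Reagents that add atoms: ozone, [O-][O+]=O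
Why: Ozonolysis with reductive work-up cleaves the only C=C bond to the aldehyde (future C9) and acetone, while the silyl ether and the primary alcohol are inert at −78 °C.

Step 4
Reactants: 7 ethyl (triphenyl-λ5-phosphanylidene)acetate
Product: 9 ethyl 2-(triphenyl-λ5-phosphanylidene)pent-4-enoate, via phosphonium bromide 8 (not isolated)
Conditions: CH2=CHCH2Br, CHCl3, reflux; then NaOH (aq), CH2Cl2, 0 °C
Reagents that add atoms: allyl bromide, C=CCBr
Why: C-Alkylation of the stabilised ylide gives the phosphonium salt, which NaOH deprotonates to the α-allyl stabilised ylide (standard ylide alkylation).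

Step 5
Reactants: 6 (4R)-6-hydroxy-4-methyl-4-[(triethylsilyl)oxy]hexanal, 9 ethyl 2-(triphenyl-λ5-phosphanylidene)pent-4-enoate
Product: 10 ethyl (2E,6R)-8-hydroxy-6-methyl-2-(prop-2-en-1-yl)-6-[(triethylsilyl)oxy]oct-2-enoate
Conditions: toluene, 80 °C
Reagents that add atoms: none
Why: Wittig olefination with an α-substituted stabilised ylide should give the E-enoate (ester trans to the chain), which places C8 and the allyl CH2 (C11) cis on the C9=C10 bond as the ring requires.

Step 6
Reactants: 10
Product: 11 ethyl (2E,6R)-6-methyl-8-oxo-2-(prop-2-en-1-yl)-6-[(triethylsilyl)oxy]oct-2-enoate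
Conditions: Dess–Martin periodinane, NaHCO3, CH2Cl2, 0 °C to rt
Reagents that add atoms: none
Why: Dess–Martin oxidation converts the primary alcohol into the aldehyde under buffered conditions that leave the silyl ether, the enoate and the skipped diene alone.

Step 7
Reactants: 11
Product: 12 ethyl (2E,6R,8R)-8-hydroxy-6-methyl-2-(prop-2-en-1-yl)-6-[(triethylsilyl)oxy]deca-2,9-dienoate
Conditions: (CH2=CH)2Zn (from CH2=CHMgBr and ZnCl2, MgBrCl removed with 1,4-dioxane), (−)-DAIB (10 mol%), toluene/Et2O, −20 to 0 °C; then NH4Cl (aq)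
Reagents that add atoms: divinylzinc, C=C[Zn]C=C
Why: Amino-alcohol-catalysed organozinc addition (Noyori/Oppolzer type): the ligand–zinc chelate should deliver vinyl to the Si face of the aldehyde and set the carbinol as 8R, deliberately the C4 epimer of the target, and the minor epimer is a diastereomer removable by chromatography.

Step 8
Reactants: 12
Product: 13 (2E,6R,8R)-6-methyl-2-(prop-2-en-1-yl)-6-[(triethylsilyl)oxy]deca-2,9-diene-1,8-diol
Conditions: i-Bu2AlH (3.5 equiv), CH2Cl2, −78 °C; then KNaC4H4O6 (aq)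
Reagents that add atoms: none
Why: i-Bu2AlH reduces the conjugated ester by 1,2-addition to the allylic alcohol (the future C14 hydroxymethyl group) without touching the alkenes or the silyl ether.

Step 9
Reactants: 13
Product: 14 (3R,5R,8E)-9-({[tert-butyl(dimethyl)silyl]oxy}methyl)-5-methyl-5-[(triethylsilyl)oxy]dodeca-1,8,11-trien-3-ol
Conditions: TBSCl (1.05 equiv), imidazole, CH2Cl2, 0 °C
Reagents that add atoms: tert-butyldimethylsilyl chloride, CC(C)(C)[Si](C)(C)Cl
Why: Silylation at 0 °C is selective for the primary allylic alcohol over the hindered secondary one, which must stay free for the tether.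

Step 10
Reactants: 14
Product: 15 (1R,2Z,5E,9R)-5-({[tert-butyl(dimethyl)silyl]oxy}methyl)-9-methyl-9-[(triethylsilyl)oxy]cyclodeca-2,5-dien-1-ol
Conditions: second-generation Grubbs catalyst RuCl2(=CHPh)(H2IMes)(PCy3) (10 mol%), 1,4-benzoquinone (20 mol%), toluene (1 mM), 80 °C
Reagents that add atoms: none
Why: Ring-closing metathesis of the two terminal alkenes closes the ten-membered ring at C3a=C11a (the trisubstituted alkene is far less reactive), and the geometry of the new alkene need not be controlled because step 14 passes through a trigonal C11a radical.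

Step 11
Reactants: 16 di(prop-2-en-1-yl) propanedioate
Product: 17 di(prop-2-en-1-yl) 2-methylidenepropanedioate
Conditions: (CH2O)n, Cu(OAc)2 (cat.), KOAc (cat.), AcOH, 100 °C; distillation
Reagents that add atoms: paraformaldehyde (as formaldehyde), C=O
Why: Knoevenagel condensation of the malonate with formaldehyde gives the doubly activated acceptor, which is used freshly distilled.

Step 12
Reactants: 15 (1R,2Z,5E,9R)-5-({[tert-butyl(dimethyl)silyl]oxy}methyl)-9-methyl-9-[(triethylsilyl)oxy]cyclodeca-2,5-dien-1-ol, 17 di(prop-2-en-1-yl) 2-methylidenepropanedioate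
Product: 18 di(prop-2-en-1-yl) 2-({[(1R,2Z,5E,9R)-5-({[tert-butyl(dimethyl)silyl]oxy}methyl)-9-methyl-9-[(triethylsilyl)oxy]cyclodeca-2,5-dien-1-yl]oxy}methyl)propanedioate
Conditions: KN(SiMe3)2 (1.0 equiv), THF, −78 °C; then 17 (1.2 equiv); AcOH, −78 °C
Reagents that add atoms: none
Why: Oxa-Michael addition of the potassium alkoxide to the methylenemalonate at −78 °C, with cold protonation of the malonate enolate, attaches C13, C3 and both carboxyl carbons to O4 with retention at C4.

Step 13
Reactants: 18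
Product: 19 2-({[(1R,2Z,5E,9R)-5-({[tert-butyl(dimethyl)silyl]oxy}methyl)-9-methyl-9-[(triethylsilyl)oxy]cyclodeca-2,5-dien-1-yl]oxy}methyl)propanedioic acid
Conditions: Pd(PPh3)4 (5 mol%), morpholine, THF, rt; then NaHSO4 (aq)
Reagents that add atoms: none
Why: Tsuji–Trost deallylation with morpholine as allyl acceptor frees both acids under near-neutral conditions, which avoids base-induced retro-Michael loss of the tether and leaves the silyl ethers intact.

Step 14
Reactants: 19
Product: 20 tricyclic lactone acid (target locants): the ten-membered ring now carries a γ-lactone (C2(=O)–O1–C11a, C3–C3a) and a tetrahydrofuran (C3–C13H2–O–C4) that share the C3–C3a bond, with CO2H on C3; H3a trans to H11a and trans to H4, CO2H cis to H3a; 4R, 6R, 11aS, 9E; silyl ethers unchanged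
Conditions: Mn(OAc)3·2H2O (2.2 equiv), KOAc, degassed AcOH (5 mM), 25 °C
Reagents that add atoms: none
Why: Mn(OAc)3 oxidises the manganese-bound malonic acid to the malonyl radical at C3, which adds 5-exo-trig to C3a of the ring alkene, and the secondary C11a radical is then oxidised by a second Mn(OAc)3 within its carboxylate complex and closes the γ-lactone by O1–C11a bond formation. The closest known reaction type is the trivalent-manganese oxidative radical cyclisation–lactonisation of unsaturated malonic acids (double annulation). The tetrahydrofuran ring closes by 5-exo-trig radical addition and the lactone by 5-exo capture of the oxidised C11a centre by the carboxyl group on C3. C3a is controlled by the O4 tether, which should attack with H4 inside and C5 outside across an anticlinal C5–C4–C3a–C11a torsion of the ten-membered ring so that C3 ends trans to O4 (hence the 4R alcohol), C11a is controlled by the forming cis-fused dioxabicyclo[3.3.0]octane, which should place the C11 chain on its convex face and so give H11a trans to H3a, and C3 is fixed by the cis fusion of the two five-membered rings. The step needs regioselectivity (carbon at C3a, oxygen at C11a), secured by the tether length, and chemoselectivity against the C9=C10 alkene and the oxygen functions, secured by intramolecularity and by the silyl ethers on O6 and O14. Both geometrical isomers of the ring alkene converge on the same C11a radical.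

Step 15
Reactants: 20
Product: 22 (3aS,4R,6R,9E,11aS)-10-({[tert-butyl(dimethyl)silyl]oxy}methyl)-4-hydroxy-6-methyl-3-methylidene-6-[(triethylsilyl)oxy]-3a,4,5,6,7,8,11,11a-octahydrocyclodeca[b]furan-2(3H)-one, via tricyclic lactone 21 (not isolated)
Conditions: toluene, 100 °C; then KN(SiMe3)2 (1.2 equiv), THF, −78 to −20 °C; NH4Cl (aq), −78 °C
Reagents that add atoms: none
Why: Heating decarboxylates the malonic-type acid through the lactone enol, and the potassium lactone enolate then expels O4 from C13 (E1cB retro-oxa-Michael, driven by the change from enolate to alkoxide) to give the exocyclic methylene and the free 4R alcohol, C3 becoming trigonal so that its configuration is of no consequence.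

Step 16
Reactants: 23 (2E)-but-2-enal
Product: 24 (2Z)-2-iodobut-2-enal
Conditions: I2, K2CO3, DMAP (20 mol%), THF/H2O, rt
Reagents that add atoms: iodine, II
Why: α-Iodination of the enal by DMAP addition, iodination of the enolate and elimination (Baylis–Hillman-type sequence) keeps CH3 trans to CHO and so gives the 2Z iodide.

Step 17
Reactants: 24
Product: 25 (2Z)-2-iodobut-2-en-1-ol
Conditions: NaBH4, CeCl3·7H2O, MeOH, 0 °C
Reagents that add atoms: none
Why: Luche reduction gives 1,2-reduction of the enal without loss of the vinylic iodide or change of the alkene geometry.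

Step 18
Reactants: 25
Product: 27 (2Z)-2-(hydroxymethyl)but-2-enoic acid, via dilithio alkoxide 26 (not isolated)
Conditions: t-BuLi (3.2 equiv), Et2O, −78 °C; then CO2 (g); HCl (aq)
Reagents that add atoms: carbon dioxide, O=C=O
Why: Deprotonation of the alcohol and iodine–lithium exchange give a configurationally stable vinyllithium that is carboxylated with retention, so that CH3 ends cis to CO2H (2Z).

Step 19
Reactants: 27
Product: 28 (2Z)-2-[(acetyloxy)methyl]but-2-enoic acid
Conditions: Ac2O, pyridine, DMAP (cat.), CH2Cl2, 0 °C to rt; then THF/H2O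
Reagents that add atoms: acetic anhydride, CC(=O)OC(C)=O
Why: Acetylation of the primary alcohol, the mixed anhydride formed at the acid being hydrolysed on aqueous work-up and the alkene geometry left untouched.

Step 20
Reactants: 22 (3aS,4R,6R,9E,11aS)-10-({[tert-butyl(dimethyl)silyl]oxy}methyl)-4-hydroxy-6-methyl-3-methylidene-6-[(triethylsilyl)oxy]-3a,4,5,6,7,8,11,11a-octahydrocyclodeca[b]furan-2(3H)-one, 28 (2Z)-2-[(acetyloxy)methyl]but-2-enoic acid
Product: 29 [(3aR,4S,6R,9E,11aS)-10-({[tert-butyl(dimethyl)silyl]oxy}methyl)-6-methyl-3-methylidene-2-oxo-6-[(triethylsilyl)oxy]-2,3,3a,4,5,6,7,8,11,11a-decahydrocyclodeca[b]furan-4-yl] (2Z)-2-[(acetyloxy)methyl]but-2-enoate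
Conditions: PPh3, DIAD, toluene, 0 °C to rt
Reagents that add atoms: none
Why: Mitsunobu esterification: the carboxylate displaces the oxyphosphonium group at C4 in an SN2 reaction with inversion, turning the 4R alcohol into the 4S ester of the target, and C4 carries the only free hydroxyl group.

Step 21
Reactants: 29
Product: 30 [(3aR,4S,6R,9E,11aS)-6-hydroxy-10-(hydroxymethyl)-6-methyl-3-methylidene-2-oxo-2,3,3a,4,5,6,7,8,11,11a-decahydrocyclodeca[b]furan-4-yl] (2Z)-2-[(acetyloxy)methyl]but-2-enoate (CNP0313132.1)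
Conditions: HF·pyridine, pyridine, THF, 0 °C to rt
Reagents that add atoms: none
Why: Buffered fluoride desilylation cleaves the primary TBS and the tertiary TES ether without harming the α-methylene lactone, the allylic acetate or the unsaturated ester, and no stereocentre is involved.

Compound list
1 | (R)-(−)-linalool, (3R)-3,7-dimethylocta-1,6-dien-3-ol | C=C[C@](C)(O)CCC=C(C)C | starting material
2 | triethyl{[(3R)-3,7-dimethylocta-1,6-dien-3-yl]oxy}silane | C=C[C@](C)(O[Si](CC)(CC)CC)CCC=C(C)C | intermediate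
3 | B-alkyl-9-BBN adduct, 9-{(3S)-3,7-dimethyl-3-[(triethylsilyl)oxy]oct-6-en-1-yl}-9-borabicyclo[3.3.1]nonane (same spatial arrangement as 2) | CC(C)=CCC[C@@](C)(O[Si](CC)(CC)CC)CCB1C2CCCC1CCC2 | intermediate
4 | (3R)-3,7-dimethyl-3-[(triethylsilyl)oxy]oct-6-en-1-ol | OCC[C@](C)(O[Si](CC)(CC)CC)CCC=C(C)C | intermediate
5 | ozonide, (3R)-5-(5,5-dimethyl-1,2,4-trioxolan-3-yl)-3-methyl-3-[(triethylsilyl)oxy]pentan-1-ol (epimers at the trioxolane carbon) | OCC[C@](C)(O[Si](CC)(CC)CC)CCC1OOC(C)(C)O1 | intermediate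
6 | (4R)-6-hydroxy-4-methyl-4-[(triethylsilyl)oxy]hexanal | OCC[C@](C)(O[Si](CC)(CC)CC)CCC=O | intermediate
7 | ethyl (triphenyl-λ5-phosphanylidene)acetate | CCOC(=O)C=P(c1ccccc1)(c1ccccc1)c1ccccc1 | starting material
8 | (1-ethoxy-1-oxopent-4-en-2-yl)triphenylphosphonium bromide (racemic) | CCOC(=O)C(CC=C)[P+](c1ccccc1)(c1ccccc1)c1ccccc1.[Br-] | intermediate
9 | ethyl 2-(triphenyl-λ5-phosphanylidene)pent-4-enoate | CCOC(=O)C(CC=C)=P(c1ccccc1)(c1ccccc1)c1ccccc1 | intermediate
10 | ethyl (2E,6R)-8-hydroxy-6-methyl-2-(prop-2-en-1-yl)-6-[(triethylsilyl)oxy]oct-2-enoate | C=CC/C(C(=O)OCC)=C\CC[C@@](C)(O[Si](CC)(CC)CC)CCO | intermediate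
11 | ethyl (2E,6R)-6-methyl-8-oxo-2-(prop-2-en-1-yl)-6-[(triethylsilyl)oxy]oct-2-enoate | C=CC/C(C(=O)OCC)=C\CC[C@@](C)(O[Si](CC)(CC)CC)CC=O | intermediate
12 | ethyl (2E,6R,8R)-8-hydroxy-6-methyl-2-(prop-2-en-1-yl)-6-[(triethylsilyl)oxy]deca-2,9-dienoate | C=CC/C(C(=O)OCC)=C\CC[C@@](C)(O[Si](CC)(CC)CC)C[C@@H](O)C=C | intermediate
13 | (2E,6R,8R)-6-methyl-2-(prop-2-en-1-yl)-6-[(triethylsilyl)oxy]deca-2,9-diene-1,8-diol | C=CC/C(CO)=C\CC[C@@](C)(O[Si](CC)(CC)CC)C[C@@H](O)C=C | intermediate
14 | (3R,5R,8E)-9-({[tert-butyl(dimethyl)silyl]oxy}methyl)-5-methyl-5-[(triethylsilyl)oxy]dodeca-1,8,11-trien-3-ol | C=CC/C(CO[Si](C)(C)C(C)(C)C)=C\CC[C@@](C)(O[Si](CC)(CC)CC)C[C@@H](O)C=C | intermediate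
15 | (1R,2Z,5E,9R)-5-({[tert-butyl(dimethyl)silyl]oxy}methyl)-9-methyl-9-[(triethylsilyl)oxy]cyclodeca-2,5-dien-1-ol | C1[C@@H](O)/C=C\C/C(CO[Si](C)(C)C(C)(C)C)=C\CC[C@@]1(C)O[Si](CC)(CC)CC | intermediate
16 | di(prop-2-en-1-yl) propanedioate (diallyl malonate) | C=CCOC(=O)CC(=O)OCC=C | starting material
17 | di(prop-2-en-1-yl) 2-methylidenepropanedioate | C=CCOC(=O)C(=C)C(=O)OCC=C | intermediate
18 | di(prop-2-en-1-yl) 2-({[(1R,2Z,5E,9R)-5-({[tert-butyl(dimethyl)silyl]oxy}methyl)-9-methyl-9-[(triethylsilyl)oxy]cyclodeca-2,5-dien-1-yl]oxy}methyl)propanedioate | C1[C@@H](OCC(C(=O)OCC=C)C(=O)OCC=C)/C=C\C/C(CO[Si](C)(C)C(C)(C)C)=C\CC[C@@]1(C)O[Si](CC)(CC)CC | intermediate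
19 | 2-({[(1R,2Z,5E,9R)-5-({[tert-butyl(dimethyl)silyl]oxy}methyl)-9-methyl-9-[(triethylsilyl)oxy]cyclodeca-2,5-dien-1-yl]oxy}methyl)propanedioic acid | C1[C@@H](OCC(C(=O)O)C(=O)O)/C=C\C/C(CO[Si](C)(C)C(C)(C)C)=C\CC[C@@]1(C)O[Si](CC)(CC)CC | intermediate
20 | tricyclic lactone acid (target locants): γ-lactone C2(=O)–O1–C11a/C3–C3a and tetrahydrofuran C3–C13H2–O–C4 sharing the C3–C3a bond, CO2H on C3 cis to H3a, H3a trans to H11a and to H4; 4R, 6R, 11aS, 9E; 6-OSiEt3, 14-OTBS | O=C1O[C@H]2C/C(CO[Si](C)(C)C(C)(C)C)=C\CC[C@@](C)(O[Si](CC)(CC)CC)C[C@H]3OC[C@@]1(C(=O)O)[C@H]23 | intermediate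
21 | tricyclic lactone: compound 20 without the CO2H group, H3 cis to H3a | O=C1O[C@H]2C/C(CO[Si](C)(C)C(C)(C)C)=C\CC[C@@](C)(O[Si](CC)(CC)CC)C[C@H]3OC[C@H]1[C@H]23 | intermediate
22 | (3aS,4R,6R,9E,11aS)-10-({[tert-butyl(dimethyl)silyl]oxy}methyl)-4-hydroxy-6-methyl-3-methylidene-6-[(triethylsilyl)oxy]-3a,4,5,6,7,8,11,11a-octahydrocyclodeca[b]furan-2(3H)-one | C=C1C(=O)O[C@H]2C/C(CO[Si](C)(C)C(C)(C)C)=C\CC[C@@](C)(O[Si](CC)(CC)CC)C[C@@H](O)[C@H]12 | intermediate
23 | (2E)-but-2-enal (crotonaldehyde) | C/C=C/C=O | starting material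
24 | (2Z)-2-iodobut-2-enal | C/C=C(\I)C=O | intermediate
25 | (2Z)-2-iodobut-2-en-1-ol | C/C=C(\I)CO | intermediate
26 | lithium (2E)-2-lithiobut-2-en-1-olate | C/C=C(\[Li])C[O-].[Li+] | intermediate
27 | (2Z)-2-(hydroxymethyl)but-2-enoic acid | C/C=C(/CO)C(=O)O | intermediate
28 | (2Z)-2-[(acetyloxy)methyl]but-2-enoic acid | C/C=C(/COC(C)=O)C(=O)O | intermediate
29 | [(3aR,4S,6R,9E,11aS)-10-({[tert-butyl(dimethyl)silyl]oxy}methyl)-6-methyl-3-methylidene-2-oxo-6-[(triethylsilyl)oxy]-2,3,3a,4,5,6,7,8,11,11a-decahydrocyclodeca[b]furan-4-yl] (2Z)-2-[(acetyloxy)methyl]but-2-enoate | C=C1C(=O)O[C@H]2C/C(CO[Si](C)(C)C(C)(C)C)=C\CC[C@@](C)(O[Si](CC)(CC)CC)C[C@H](OC(=O)/C(=C\C)COC(C)=O)[C@H]12 | intermediate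
30 | [(3aR,4S,6R,9E,11aS)-6-hydroxy-10-(hydroxymethyl)-6-methyl-3-methylidene-2-oxo-2,3,3a,4,5,6,7,8,11,11a-decahydrocyclodeca[b]furan-4-yl] (2Z)-2-[(acetyloxy)methyl]but-2-enoate | C=C1C(=O)O[C@H]2C/C(CO)=C\CC[C@@](C)(O)C[C@H](OC(=O)/C(=C\C)COC(C)=O)[C@H]12 | target

Total step count: 21
Longest linear sequence: 15 steps (steps 1–3, 5–10, 12–15, 20 and 21, from 1)

Steps most likely to fail

Step 14. The C11a radical may be lost by hydrogen abstraction or by elimination before it is oxidised, and the facial selectivity of either ring closure may be poor. The fallback separates the two bond formations; it sets out from 18 and comes back at 20. Compound 18 is brominated at the malonate carbon (NaH, BrCl2CCCl2Br, THF, 0 °C) to di(prop-2-en-1-yl) 2-bromo-2-(alkoxymethyl)propanedioate F1. Bromine-atom-transfer radical cyclisation (CuBr, tris(2-pyridylmethyl)amine, CH2Cl2, rt) then forms the C3–C3a bond and gives the tetrahydrofuran bromide F2 with bromine on C11a. Cleavage of the allyl esters (Pd(PPh3)4, morpholine) and silver-assisted displacement of bromide by a carboxyl group (AgOAc, MeCN) close the O1–C11a bond and give 20.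

Step 20. Elimination may compete with substitution at the hindered C4 carbinol, and the phosphine may add to the methylene lactone. The fallback replaces the SN2 inversion by an oxidation–reduction sequence; it sets out from 22 and comes back at 29. Dess–Martin oxidation of 22 gives the C4 ketone F3. Reduction with NaBH4/CeCl3·7H2O at −78 °C, with hydride expected on the face opposite the lactone substituent on C3a, gives the 4S alcohol F4. Yamaguchi esterification of that alcohol with 28 (2,4,6-trichlorobenzoyl chloride, Et3N, DMAP, toluene) gives 29.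

Step 10. Oligomerisation may outrun closure of the strained ten-membered ring, and the skipped diene may suffer alkene migration. The fallback closes the C4–C3a bond by a Nozaki–Hiyama–Kishi reaction; it sets out from 6 and comes back at 15. Ylide 7 is alkylated with (Z)-3-bromo-1-iodoprop-1-ene and deprotonated to the iodoallyl ylide F5. Wittig reaction of that ylide with 6 gives the hydroxy iodo-diene ester F6, and Dess–Martin oxidation gives the aldehyde F7. CrCl2 with NiCl2 (cat.) in DMSO/THF at high dilution closes the ring to the cyclic allylic alcohol F8, whose 7R epimer is separated from its diastereomer by chromatography. Reduction with i-Bu2AlH gives the diol F9, and TBSCl/imidazole at 0 °C gives 15.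

Further compounds
F1 | step 14 | di(prop-2-en-1-yl) 2-bromo-2-({[(1R,2Z,5E,9R)-5-({[tert-butyl(dimethyl)silyl]oxy}methyl)-9-methyl-9-[(triethylsilyl)oxy]cyclodeca-2,5-dien-1-yl]oxy}methyl)propanedioate | C1[C@@H](OCC(Br)(C(=O)OCC=C)C(=O)OCC=C)/C=C\C/C(CO[Si](C)(C)C(C)(C)C)=C\CC[C@@]1(C)O[Si](CC)(CC)CC
F2 | step 14 | tetrahydrofuran bromide (target locants): C3–C13H2–O–C4 ring closed on C3a, two allyl ester groups on C3, bromine on C11a (epimers at C11a), H3a trans to H4 | O=C(OCC=C)C1(C(=O)OCC=C)CO[C@@H]2C[C@](C)(O[Si](CC)(CC)CC)CC/C=C(CO[Si](C)(C)C(C)(C)C)\CC(Br)[C@@H]12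
F3 | step 20 | (3aR,6R,9E,11aS)-10-({[tert-butyl(dimethyl)silyl]oxy}methyl)-6-methyl-3-methylidene-6-[(triethylsilyl)oxy]-3,3a,5,6,7,8,11,11a-octahydrocyclodeca[b]furan-2,4-dione | C=C1C(=O)O[C@H]2C/C(CO[Si](C)(C)C(C)(C)C)=C\CC[C@@](C)(O[Si](CC)(CC)CC)CC(=O)[C@H]12
F4 | step 20 | (3aS,4S,6R,9E,11aS)-10-({[tert-butyl(dimethyl)silyl]oxy}methyl)-4-hydroxy-6-methyl-3-methylidene-6-[(triethylsilyl)oxy]-3a,4,5,6,7,8,11,11a-octahydrocyclodeca[b]furan-2(3H)-one | C=C1C(=O)O[C@H]2C/C(CO[Si](C)(C)C(C)(C)C)=C\CC[C@@](C)(O[Si](CC)(CC)CC)C[C@H](O)[C@H]12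
F5 | step 10 | ethyl (4Z)-5-iodo-2-(triphenyl-λ5-phosphanylidene)pent-4-enoate | CCOC(=O)C(C/C=C\I)=P(c1ccccc1)(c1ccccc1)c1ccccc1
F6 | step 10 | ethyl (2E,6R)-8-hydroxy-2-[(2Z)-3-iodoprop-2-en-1-yl]-6-methyl-6-[(triethylsilyl)oxy]oct-2-enoate | I/C=C\C/C(C(=O)OCC)=C\CC[C@@](C)(O[Si](CC)(CC)CC)CCO
F7 | step 10 | ethyl (2E,6R)-2-[(2Z)-3-iodoprop-2-en-1-yl]-6-methyl-8-oxo-6-[(triethylsilyl)oxy]oct-2-enoate | I/C=C\C/C(C(=O)OCC)=C\CC[C@@](C)(O[Si](CC)(CC)CC)CC=O
F8 | step 10 | ethyl (1E,5R,7R,8Z)-7-hydroxy-5-methyl-5-[(triethylsilyl)oxy]cyclodeca-1,8-diene-1-carboxylate | C1[C@@H](O)/C=C\C/C(C(=O)OCC)=C\CC[C@@]1(C)O[Si](CC)(CC)CC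
F9 | step 10 | (1R,2Z,5E,9R)-5-(hydroxymethyl)-9-methyl-9-[(triethylsilyl)oxy]cyclodeca-2,5-dien-1-ol | C1[C@@H](O)/C=C\C/C(CO)=C\CC[C@@]1(C)O[Si](CC)(CC)CC
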